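Ring numbering: O1, C2 (ring A, 4-hydroxy-3-methoxyphenyl), C3 (Me), C4 (Me), C5 (ring B, 3-hydroxy-4,5-dimethoxyphenyl). The target is (2S,3S,4R,5R), that is 2,5-cis, 2,3-trans, 3,4-cis, 4,5-trans.
Structural feature used: C5 is benzylic to ring B, whose para-methoxy group can carry positive charge. The O1–C5–C4–C3 segment is therefore treated as a 2-aryl-3-methylcyclopropane-1,1-diester opened at its aryl-bearing carbon, and O1–C2 as the C=O of a ring A aldehyde.
Disconnections: both phenols ⇒ benzyl ethers; C3 methyl ⇒ CH2OH ⇒ CO2Me ⇒ geminal diester; tetrahydrofuran ⇒ (O1–C5 and C2–C3) cis-cyclopropane diester + O-benzylvanillin; cyclopropane ⇒ Z-propenylarene + malonate carbene; alkene ⇒ ring B aldehyde.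
Ring order: the cyclopropane is made first by asymmetric carbene transfer. It is then consumed as the tetrahydrofuran, the only ring of the target that must be built, is closed.

Key step: step 5

Assumption: the facial sense of the copper/bis(oxazoline) catalyst on the Z-alkene is not predicted here, so the ligand is written as its (S,S) form and its mirror image is used if a trial run shows the (2R,3R)-cyclopropane.

Step 1
Reactants: 1 3-hydroxy-4,5-dimethoxybenzaldehyde
Product: 2 3-benzyloxy-4,5-dimethoxybenzaldehyde
Conditions: BnBr (1.2 equiv), K2CO3, DMF, rt → 50 °C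
Reagents that add atoms: benzyl bromide, BrCc1ccccc1
Why: Williamson ether synthesis, in which the phenoxide of 1 is alkylated by benzyl bromide in an SN2 reaction to give a benzyl ether that tolerates every later step up to the final hydrogenolysis; no stereocentre is formed.

Step 2
Reactants: 2 3-benzyloxy-4,5-dimethoxybenzaldehyde
Product: 3 (Z)-1-benzyloxy-2,3-dimethoxy-5-(prop-1-en-1-yl)benzene
Conditions: EtPPh3Br, KN(SiMe3)2, THF, 0 °C; then 2, −78 °C → rt; chromatography on AgNO3-impregnated silica
Reagents that add atoms: ethyltriphenylphosphonium bromide, CC[P+](c1ccccc1)(c1ccccc1)c1ccccc1.[Br-]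
Why: Wittig olefination with a non-stabilised ylide under lithium-free, kinetically controlled conditions should favour the Z-alkene, whose geometry later becomes the cis aryl/methyl relationship of the cyclopropane, and residual E-isomer is removed on the silver-loaded silica.

Step 3
Reactants: 4 dimethyl malonate
Product: 5 dimethyl 2-(phenyl-λ3-iodanylidene)malonate (phenyliodonium ylide of dimethyl malonate)
Conditions: PhI(OAc)2, KOH, MeCN, 0 °C
Reagents that add atoms: (diacetoxyiodo)benzene, CC(=O)OI(OC(C)=O)c1ccccc1
Why: Iodonium ylide formation, in which the malonate carbanion displaces both acetates from the hypervalent iodine reagent, gives a storable carbene source in place of the diazo compound; no stereocentre is formed.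

Step 4
Reactants: 3 (Z)-1-benzyloxy-2,3-dimethoxy-5-(prop-1-en-1-yl)benzene; 5 phenyliodonium ylide of dimethyl malonate
Product: 6 dimethyl (2S,3S)-2-(3-benzyloxy-4,5-dimethoxyphenyl)-3-methylcyclopropane-1,1-dicarboxylate (aryl and methyl cis)
Conditions: 5 (1.5 equiv), Cu(MeCN)4PF6 (5 mol %), ligand L (6 mol %), 4 Å MS, toluene, 0 °C → rt; L = 2,2'-[1,3-bis(4-tert-butylphenyl)propane-2,2-diyl]bis[(4S)-4-phenyl-4,5-dihydro-1,3-oxazole]
Reagents that add atoms: none
Why: Copper-carbene cyclopropanation by carbene transfer from an iodonium ylide under monovalent copper/bis(oxazoline) catalysis, a reaction type known for cis-1,2-disubstituted styrenes; the addition is concerted and syn, so the Z geometry is copied into the cis-2,3 relationship, while the pocket of the side-arm ligand selects the alkene face and sets both stereocentres together.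

Step 5
Reactants: 6 dimethyl (2S,3S)-2-(3-benzyloxy-4,5-dimethoxyphenyl)-3-methylcyclopropane-1,1-dicarboxylate; 7 4-benzyloxy-3-methoxybenzaldehyde (O-benzylvanillin, commercial)
Product: 9 dimethyl (2R,4R,5R)-2-(4-benzyloxy-3-methoxyphenyl)-5-(3-benzyloxy-4,5-dimethoxyphenyl)-4-methyltetrahydrofuran-3,3-dicarboxylate (2,5-cis and 4,5-trans), via oxocarbenium malonate zwitterion 8 (not isolated)
Conditions: Sn(OTf)2 (10 mol %), 7 (3 equiv), 4 Å MS, CH2Cl2, −20 → 0 °C
Reagents that add atoms: none
Why: Divalent tin chelates the two ester carbonyls of 6 and polarises the cyclopropane bond between the malonate carbon and the ring B benzylic carbon; the carbonyl oxygen of 7 attacks that carbon from the rear within a tight ion pair (SN2-like, O1–C5 formed with inversion) and gives zwitterion 8, with strain release making the opening irreversible. The tin malonate carbon of 8 then adds to the oxocarbenium carbon (C2–C3), an aldol-type closure of the five-membered ring that is 5-enolexo for the nucleophile and formally 5-endo-trig for the C=O+ bond, which is tolerated because the acceptor is a cation whose geometry allows the attack angle in an envelope. The closest known reaction type is the Lewis-acid-catalysed formal (3+2) annulation of 2-arylcyclopropane-1,1-diesters with aldehydes, which is stereospecific at the donor carbon, 2,5-cis selective and documented for 2,3-disubstituted cyclopropanes. C5 (R) is fixed by the configuration of the cyclopropane carbon through inversion and C4 (R) is carried over untouched, so the cis aryl/methyl pair of 6 becomes the 4,5-trans pair of 9; C2 (R in 9) is fixed by the envelope transition state in which the E-oxocarbenium ion holds ring A, ring B and the C4 methyl pseudo-equatorial, which gives the 2,5-cis ring. The step needs cleavage of the bond to the aryl-bearing carbon rather than the bond to the methyl-bearing carbon, which the para-methoxy group of ring B secures, and it needs capture of the ion pair before it separates or the cyclopropane epimerises, which the excess of the electron-rich and strongly nucleophilic aldehyde, the low temperature and the tempering effect of the two meta oxygen substituents of ring B should secure.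

Step 6
Reactants: 9 dimethyl (2R,4R,5R)-2-(4-benzyloxy-3-methoxyphenyl)-5-(3-benzyloxy-4,5-dimethoxyphenyl)-4-methyltetrahydrofuran-3,3-dicarboxylate
Product: 10 methyl (2S,4R,5R)-2-(4-benzyloxy-3-methoxyphenyl)-5-(3-benzyloxy-4,5-dimethoxyphenyl)-4-methyltetrahydrofuran-3-carboxylate as a mixture of C3 epimers
Conditions: LiCl, H2O, DMSO, 150 °C
Reagents that add atoms: none
Why: Krapcho dealkoxycarbonylation, in which chloride attacks an ester methyl group in an SN2 reaction, the carboxylate loses CO2 and C3 is protonated by water under neutral conditions that leave the benzyl ethers and C2, C4 and C5 alone; C3 is formed without reliable control and is corrected in step 7.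

Step 7
Reactants: 10 monoester as a mixture of C3 epimers
Product: 11 methyl (2S,3S,4R,5R)-2-(4-benzyloxy-3-methoxyphenyl)-5-(3-benzyloxy-4,5-dimethoxyphenyl)-4-methyltetrahydrofuran-3-carboxylate (2,3-trans and 3,4-cis)
Conditions: NaOMe (0.5 equiv), MeOH–THF, 50 °C; chromatography, minor epimer resubmitted
Reagents that add atoms: none
Why: Base-mediated epimerisation under thermodynamic control through reversible deprotonation at C3, the only acidic site; the ester should settle trans to the neighbouring ring A aryl group on the face that holds only the C4 methyl, because the other epimer crowds both aryl groups and the ester onto one face, and E1cB ring opening is held back because the C2–O1 bond lies nearly orthogonal to the carbanion p orbital (the reverse of a 5-endo-trig addition).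

Step 8
Reactants: 11 methyl (2S,3S,4R,5R)-tetrahydrofuran-3-carboxylate
Product: 12 [(2S,3R,4R,5R)-2-(4-benzyloxy-3-methoxyphenyl)-5-(3-benzyloxy-4,5-dimethoxyphenyl)-4-methyltetrahydrofuran-3-yl]methanol
Conditions: LiAlH4, THF, 0 °C
Reagents that add atoms: none
Why: Ester reduction with LiAlH4 (hydride addition, alkoxide loss, second hydride addition) gives the primary alcohol quickly at low temperature, so C3 is not epimerised and the ethers are untouched.

Step 9
Reactants: 12 [(2S,3R,4R,5R)-tetrahydrofuran-3-yl]methanol
Product: 13 [(2S,3R,4R,5R)-2-(4-benzyloxy-3-methoxyphenyl)-5-(3-benzyloxy-4,5-dimethoxyphenyl)-4-methyltetrahydrofuran-3-yl]methyl 4-methylbenzenesulfonate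
Conditions: TsCl, Et3N, DMAP (cat.), CH2Cl2, 0 °C → rt
Reagents that add atoms: 4-toluenesulfonyl chloride, Cc1ccc(cc1)S(Cl)(=O)=O
Why: DMAP-catalysed sulfonylation of a primary alcohol turns the hydroxyl group into a leaving group without touching any bond to a stereocentre.

Step 10
Reactants: 13 primary tosylate
Product: 14 (2S,3S,4R,5R)-2-(4-benzyloxy-3-methoxyphenyl)-5-(3-benzyloxy-4,5-dimethoxyphenyl)-3,4-dimethyltetrahydrofuran
Conditions: LiEt3BH, THF, 0 °C → rt
Reagents that add atoms: none
Why: SN2 hydride displacement of a primary sulfonate with LiEt3BH, a strongly nucleophilic hydride suited to β-branched primary tosylates, turns CH2OTs into the C3 methyl group and leaves all four stereocentres and the benzyl ethers unchanged.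

Step 11
Reactants: 14 bis(benzyl ether) of the target
Product: 15 (2S,3S,4R,5R)-2-(4-hydroxy-3-methoxyphenyl)-5-(3-hydroxy-4,5-dimethoxyphenyl)-3,4-dimethyltetrahydrofuran (CNP0022199.2)
Conditions: H2 (1 atm), 10% Pd/C, EtOAc–MeOH, rt, hydrogen uptake monitored
Reagents that add atoms: none
Why: Catalytic hydrogenolysis cleaves the two unhindered primary O-benzyl bonds much faster than the secondary, flanked C2–O1 and C5–O1 bonds of the ring, so in a neutral solvent and with the reaction stopped at two equivalents of hydrogen the tetrahydrofuran and its stereocentres should survive.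

Compound list
1 | 3-hydroxy-4,5-dimethoxybenzaldehyde | COc1cc(C=O)cc(O)c1OC | starting material
2 | 3-benzyloxy-4,5-dimethoxybenzaldehyde | COc1cc(C=O)cc(OCc2ccccc2)c1OC | intermediate
3 | (Z)-1-benzyloxy-2,3-dimethoxy-5-(prop-1-en-1-yl)benzene | C/C=C\c1cc(OCc2ccccc2)c(OC)c(OC)c1 | intermediate
4 | dimethyl malonate | COC(=O)CC(=O)OC | starting material
5 | phenyliodonium ylide of dimethyl malonate | COC(=O)[C-](C(=O)OC)[I+]c1ccccc1 | intermediate
6 | dimethyl (2S,3S)-2-(3-benzyloxy-4,5-dimethoxyphenyl)-3-methylcyclopropane-1,1-dicarboxylate (cis) | COC(=O)C1(C(=O)OC)[C@H](c2cc(OCc3ccccc3)c(OC)c(OC)c2)[C@@H]1C | intermediate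
7 | 4-benzyloxy-3-methoxybenzaldehyde | COc1cc(C=O)ccc1OCc1ccccc1 | starting material
8 | oxocarbenium malonate zwitterion, drawn without the bound tin (C5 already inverted, E-oxocarbenium) | COC(=O)[C-](C(=O)OC)[C@@H](C)[C@H](c1cc(OCc2ccccc2)c(OC)c(OC)c1)/[O+]=C/c1ccc(OCc2ccccc2)c(OC)c1 | intermediate
9 | dimethyl (2R,4R,5R)-2-(4-benzyloxy-3-methoxyphenyl)-5-(3-benzyloxy-4,5-dimethoxyphenyl)-4-methyltetrahydrofuran-3,3-dicarboxylate | COc1cc([C@H]2O[C@@H](c3cc(OCc4ccccc4)c(OC)c(OC)c3)[C@H](C)C2(C(=O)OC)C(=O)OC)ccc1OCc1ccccc1 | intermediate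
10 | methyl (2S,4R,5R)-2-(4-benzyloxy-3-methoxyphenyl)-5-(3-benzyloxy-4,5-dimethoxyphenyl)-4-methyltetrahydrofuran-3-carboxylate, C3 epimer mixture (C2 descriptor changes through CIP priorities only) | COc1cc([C@H]2O[C@@H](c3cc(OCc4ccccc4)c(OC)c(OC)c3)[C@H](C)C2C(=O)OC)ccc1OCc1ccccc1 | intermediate
11 | methyl (2S,3S,4R,5R)-2-(4-benzyloxy-3-methoxyphenyl)-5-(3-benzyloxy-4,5-dimethoxyphenyl)-4-methyltetrahydrofuran-3-carboxylate | COc1cc([C@H]2O[C@@H](c3cc(OCc4ccccc4)c(OC)c(OC)c3)[C@H](C)[C@@H]2C(=O)OC)ccc1OCc1ccccc1 | intermediate
12 | [(2S,3R,4R,5R)-2-(4-benzyloxy-3-methoxyphenyl)-5-(3-benzyloxy-4,5-dimethoxyphenyl)-4-methyltetrahydrofuran-3-yl]methanol (C3 descriptor changes through CIP priorities only) | COc1cc([C@H]2O[C@@H](c3cc(OCc4ccccc4)c(OC)c(OC)c3)[C@H](C)[C@@H]2CO)ccc1OCc1ccccc1 | intermediate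
13 | [(2S,3R,4R,5R)-2-(4-benzyloxy-3-methoxyphenyl)-5-(3-benzyloxy-4,5-dimethoxyphenyl)-4-methyltetrahydrofuran-3-yl]methyl 4-methylbenzenesulfonate | COc1cc([C@H]2O[C@@H](c3cc(OCc4ccccc4)c(OC)c(OC)c3)[C@H](C)[C@@H]2COS(=O)(=O)c5ccc(C)cc5)ccc1OCc1ccccc1 | intermediate
14 | (2S,3S,4R,5R)-2-(4-benzyloxy-3-methoxyphenyl)-5-(3-benzyloxy-4,5-dimethoxyphenyl)-3,4-dimethyltetrahydrofuran | COc1cc([C@H]2O[C@@H](c3cc(OCc4ccccc4)c(OC)c(OC)c3)[C@H](C)[C@@H]2C)ccc1OCc1ccccc1 | intermediate
15 | (2S,3S,4R,5R)-2-(4-hydroxy-3-methoxyphenyl)-5-(3-hydroxy-4,5-dimethoxyphenyl)-3,4-dimethyltetrahydrofuran | COc1cc([C@H]2O[C@@H](c3cc(O)c(OC)c(OC)c3)[C@H](C)[C@@H]2C)ccc1O | target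

Total step count: 11. Longest linear sequence: 10 steps (1 → 15 through steps 1, 2 and 4–11). Step 3 is a one-step side branch.

Steps most likely to fail

1. Step 5 (annulation).
- What may go wrong: the Lewis acid may open the strained cis-cyclopropane to a free benzylic cation before the aldehyde arrives. Inversion at C5 would then be lost, either through epimerisation of the cyclopropane to its trans isomer or through scrambling at C5. Proton loss from the opened form to a styrenyl malonate could also compete.
- Fallback (sets out from 6 and 7, comes back at 9): the two bonds are made in separate operations.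
- Aldehyde 7 is reduced (NaBH4, MeOH) to (4-benzyloxy-3-methoxyphenyl)methanol F1.
- As an alcohol, F1 is a stronger nucleophile than the aldehyde. It opens 6 at the ring B benzylic carbon with inversion under Cu(OTf)2 catalysis (CH2Cl2, 0 °C), the known alcohol ring opening of donor–acceptor cyclopropanes. This gives dimethyl 2-[(1R,2R)-1-[(4-benzyloxy-3-methoxyphenyl)methoxy]-1-(3-benzyloxy-4,5-dimethoxyphenyl)propan-2-yl]malonate F2.
- DDQ with catalytic InCl3 and Cu(OTf)2 in CH2Cl2 then abstracts hydride from the dialkoxybenzyl CH2 of F2. This is an intramolecular cross-dehydrogenative coupling of a benzyl ether with a malonate. It produces zwitterion 8 when no cyclopropane is left to epimerise, and 8 closes to 9 through the same envelope as in step 5.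

2. Step 7 (together with step 6).
- What may go wrong: the thermodynamic bias may be too small, because the ester is cis to the C4 methyl in one epimer and cis to ring A in the other. Slow base-induced opening of the ring may also erode material over repeated recycling.
- Fallback (sets out from 9, comes back at 12): C3 is fixed by differentiating the two esters and removing one carbon with retention, not by an equilibrium.
- LiAlH(OtBu)3 in THF at reflux reduces only one ester of a malonate. Here it should choose the ester trans to ring A (on the face of the C4 methyl). This gives methyl (2R,3S,4R,5R)-2-(4-benzyloxy-3-methoxyphenyl)-5-(3-benzyloxy-4,5-dimethoxyphenyl)-3-(hydroxymethyl)-4-methyltetrahydrofuran-3-carboxylate F3.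
- Silylation (TBSCl, imidazole, DMF) gives the tert-butyldimethylsilyl ether of the hydroxy ester F4.
- i-Bu2AlH in toluene at −78 °C gives (2R,3S,4R,5R)-2-(4-benzyloxy-3-methoxyphenyl)-5-(3-benzyloxy-4,5-dimethoxyphenyl)-3-[(tert-butyldimethylsilyloxy)methyl]-4-methyltetrahydrofuran-3-carbaldehyde F5.
- Tsuji–Wilkinson decarbonylation with stoichiometric RhCl(PPh3)3 in refluxing toluene replaces CHO by H with retention and gives the tert-butyldimethylsilyl ether of alcohol 12 F6.
- Bu4NF in THF releases 12.

3. Step 4 (asymmetric cyclopropanation).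
- What may go wrong: carbene transfer to the hindered cis-alkene may be slow, with competing self-decomposition of the ylide. Facial discrimination may be incomplete. A stepwise addition on the electron-rich styrene could leak into the trans series.
- Fallback (sets out from 3 and 4, comes back at 6): a racemic synthesis followed by resolution.
- Diazo transfer to 4 (4-acetamidobenzenesulfonyl azide, Et3N, MeCN) gives dimethyl diazomalonate F7.
- Rh2(esp)2 (0.5 mol %, CH2Cl2, rt) transfers the carbene stereospecifically to 3. The product is the racemic cis-cyclopropane, that is 6 together with its mirror image dimethyl (2R,3R)-2-(3-benzyloxy-4,5-dimethoxyphenyl)-3-methylcyclopropane-1,1-dicarboxylate F8.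
- Preparative chromatography on an amylose tris(3,5-dimethylphenylcarbamate) stationary phase separates the two and delivers 6.

Further compounds
F1 | step 5 | (4-benzyloxy-3-methoxyphenyl)methanol | COc1cc(CO)ccc1OCc1ccccc1
F2 | step 5 | dimethyl 2-[(1R,2R)-1-[(4-benzyloxy-3-methoxyphenyl)methoxy]-1-(3-benzyloxy-4,5-dimethoxyphenyl)propan-2-yl]malonate | COC(=O)C(C(=O)OC)[C@@H](C)[C@H](c1cc(OCc2ccccc2)c(OC)c(OC)c1)OCc1ccc(OCc2ccccc2)c(OC)c1
F3 | step 7 | methyl (2R,3S,4R,5R)-2-(4-benzyloxy-3-methoxyphenyl)-5-(3-benzyloxy-4,5-dimethoxyphenyl)-3-(hydroxymethyl)-4-methyltetrahydrofuran-3-carboxylate | COc1cc([C@H]2O[C@@H](c3cc(OCc4ccccc4)c(OC)c(OC)c3)[C@H](C)[C@@]2(CO)C(=O)OC)ccc1OCc1ccccc1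
F4 | step 7 | methyl (2R,3S,4R,5R)-2-(4-benzyloxy-3-methoxyphenyl)-5-(3-benzyloxy-4,5-dimethoxyphenyl)-3-[(tert-butyldimethylsilyloxy)methyl]-4-methyltetrahydrofuran-3-carboxylate | COc1cc([C@H]2O[C@@H](c3cc(OCc4ccccc4)c(OC)c(OC)c3)[C@H](C)[C@@]2(CO[Si](C)(C)C(C)(C)C)C(=O)OC)ccc1OCc1ccccc1
F5 | step 7 | (2R,3S,4R,5R)-2-(4-benzyloxy-3-methoxyphenyl)-5-(3-benzyloxy-4,5-dimethoxyphenyl)-3-[(tert-butyldimethylsilyloxy)methyl]-4-methyltetrahydrofuran-3-carbaldehyde | COc1cc([C@H]2O[C@@H](c3cc(OCc4ccccc4)c(OC)c(OC)c3)[C@H](C)[C@@]2(CO[Si](C)(C)C(C)(C)C)C=O)ccc1OCc1ccccc1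
F6 | step 7 | tert-butyl{[(2S,3R,4R,5R)-2-(4-benzyloxy-3-methoxyphenyl)-5-(3-benzyloxy-4,5-dimethoxyphenyl)-4-methyltetrahydrofuran-3-yl]methoxy}dimethylsilane | COc1cc([C@H]2O[C@@H](c3cc(OCc4ccccc4)c(OC)c(OC)c3)[C@H](C)[C@@H]2CO[Si](C)(C)C(C)(C)C)ccc1OCc1ccccc1
F7 | step 4 | dimethyl diazomalonate | COC(=O)C(=[N+]=[N-])C(=O)OC
F8 | step 4 | dimethyl (2R,3R)-2-(3-benzyloxy-4,5-dimethoxyphenyl)-3-methylcyclopropane-1,1-dicarboxylate | COC(=O)C1(C(=O)OC)[C@@H](c2cc(OCc3ccccc3)c(OC)c(OC)c2)[C@H]1C
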